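To choose among the four one-sided charges, the curve of links against time comes first, drawn in logarithms of what is still missing.

| flask | first end groups | one-sided end groups | gas | remark | time |
|---|---|---|---|---|---|
| delta | 2 M | 0.044 M | 200 mM (held) | run made earlier |  |
| beta | 2 M | 0.11 M | 200 mM (held) | run made earlier |  |
| blue | 2.0 M | 0.0300 M | 200 mM (held) |  | 8.0 h |
| violet | 2.0 M | 0.0400 M | 200 mM (held) |  | 8.0 h |
| teal | 2.0 M | 0.0600 M | 200 mM (held) |  | 8.0 h |
| red | 2.0 M | 0.100 M | 200 mM (held) |  | 8.0 h |

| run | time / h | links / % |
|---|---|---|
| delta | 0.333 | 90.4 |
| delta | 1.00 | 97.2 |
| delta | 2.00 | 97.8 |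
| delta | 3.00 | 97.7 |
| delta | 4.00 | 97.3 |
| beta | 0.333 | 87.3 |
| beta | 1.00 | 94.1 |
| beta | 2.00 | 94.8 |
| beta | 3.00 | 94.7 |
| beta | 4.00 | 94.6 |

(readings scatter by 0.3 percentage points)

- at the start none of the gas is in solution
- a reading or a percentage of links counts all its forms, free or not
- the concentration of links that is asked is that of its free form alone
- "hardly changes" means that all values lie within two and a half points (for a concentration: within two and a half percent of the largest)

- [links] (only what is free in solution) at the end for blue, violet, teal, red, in this order
- the shape of the row from first to last (falls, then rises / falls all the way / rises, then falls / hardly changes / rises all the way)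

Red's ceiling is 1.90 M: the ceiling on links, their theoretical yield, is the charge of first end groups less the charge of one-sided end groups, on the reading that each one-sided end group takes one first end group away.

In delta this ceiling is 97.8 % of the first end groups charged. The whole of it is missing at the start, and at 0.333 h the gap has shrunk to 7.4 percentage points, a fall of 1.12 powers of ten. By 1.00 h the gap is 0.6 points, a further 1.09 powers of ten in twice the time, so the logarithmic line bends there, and this gap is a reading with a scatter of 0.3 points. The knee gives way to the level: delta reads 97.8 % at 2.00 h. Beta, with a ceiling of 94.5 % reckoned from its charge, reads 94.8 % at 2.00 h.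

The asked time of 8.0 h is later than these levels begin, so this reckoning puts links in all forms at the ceiling, 1.97 M in blue and 1.90 M in red. The readings count every form, so it gives no number for the free form.

The forecast gives 1.965 M, 1.955 M, 1.935 M and 1.895 M, a row that falls all the way. Of the free share it says: “this is an assumption and the real value could be lower”.

The simulation gives 0.530 M, 0.530 M, 0.530 M and 0.530 M for blue, violet, teal and red, so the row hardly changes.

    first end groups + second end groups → links (k = 0.0120 L mol⁻¹ s⁻¹)
    gas ⇌ second end groups, rate k2*(csat - [second end groups]) (kL = 0.140 s⁻¹)
    second end groups ⇌ dormant form (K = 140, k = 0.00840 s⁻¹)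
    crystals ⇌ links, rate k4*(cs4 - [links]) while solid is left; crystals form when [links] > cs4 (solubility = 0.530 M, k = 0.0120 s⁻¹)
    first end groups + one-sided end groups → capped ends (k = 0.140 L mol⁻¹ s⁻¹)

At 8.00 h crystals in red stand at 68.5 % of the first end groups charged, counted in links too. Red's ceiling of 1.90 M, less its free 0.530 M, leaves 1.37 M of links outside the solution. Blue's ceiling of 1.97 M, less its free 0.530 M, leaves 1.44 M, with crystals in blue at 72.0 % of the first end groups charged.

All runs were computed for substances that don't exist; the scatter is artificial.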